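## Structural features

The target 13 is a 2-aryl-3-(hydroxymethyl)-2,3-dihydro-1-benzofuran in which ring A (the benzo ring) is fused through C3a and C7a to a dihydrofuran ring made up of O1, C2, C3, C3a and C7a. Ring A carries a methoxy group at C7 and a methyl propanoate chain at C5. C2 carries ring B (4-hydroxy-3,5-dimethoxyphenyl) and C3 carries the hydroxymethyl carbon C9. C2 and C3 are the only stereocentres, they stand next to each other, and the structure reads as 2S,3R, which places ring B and C9 trans on the five-membered ring. Fragile points are C2 (a benzylic ether carbon between O1 and an oxygen-rich aryl ring, ionised by acid and open to hydrogenolysis), the free phenol of ring B (easily oxidised to a quinone methide) and, at the ester stage, the acidic C3–H, whose removal can open the ring by β-elimination of the ring-A phenoxide. Two carbons at the carboxylate oxidation level, C9 and the chain carboxyl, must be told apart, because only C9 ends as an alcohol. The real difficulty is absolute control over the adjacent C2/C3 pair at the moment the O1–C2 bond is made and C9 is attached. The key step uses the fact that O1, C2, C3 and C9 are exactly what a ring-A phenol oxygen and one molecule of CO add across the C2=C3 double bond of an (E)-2-hydroxystilbene, so that alkene geometry can be translated into the trans ring.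

## Logic of the disconnections

13 ⇒ 11. No skeletal bond is cut. The side-chain Cα–Cβ single bond is traced back to a double bond and the ring-B phenol to its benzyl ether, with 12 as the half-reduced stage that is passed through. The gain is that the oxidisable phenol stays masked through every basic, oxidising or metal-mediated step and is released without a step of its own. The demand on the forward step is chemoselectivity: the alkene and the O–benzyl bond must go while the benzylic C2–O1 bond stays.

11 ⇒ 9 + 10. The side-chain Cα=Cβ bond is cut (olefination of an aldehyde at C5). This brings the only ester of the target into the molecule after the hydride reduction, so C9 and the chain carboxyl never coexist as esters. The demand is an olefination mild enough for a free primary alcohol and for the C2/C3 pair.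

9 ⇒ 7 (through 8). Two functional-group changes: the C9 alcohol is traced back to a methyl ester and the C5 aldehyde to its dioxolane. The gain is that C9 becomes a carboxyl carbon, the retron of a carbonylation. The demand is a hydride that spares the acetal, followed by acid mild enough not to ionise C2.

7 ⇒ 6. O1–C2 and C3–C9 are cut together. This removes the dihydrofuran ring, both stereocentres and one carbon at once and leaves an achiral (E)-stilbene. The forward step must choose one alkene face, close the ring in the 5-endo mode and trap the C3–palladium bond with CO before β-hydride elimination. In 6 the ring-A phenol is free (it is the nucleophile) and the ring-B phenol is benzylated (a free para-hydroxystyrene unit would be oxidised by the quinone). The C5 carbon is kept as an acetal and not as an aldehyde: this keeps the phenol nucleophilic and makes the ring-A phenoxide of 7 a poor leaving group for ring opening.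

6 ⇒ 3 + 5. The aryl–alkenyl bond C3–C3a is cut (Heck coupling). This gives two benzenoid pieces of similar size, and the E geometry follows from syn insertion and syn β-hydride elimination. The demand is arylation at the terminal alkene carbon in the presence of a free ortho-phenol. The acetal is placed before this coupling, so the acid needed for acetalisation never meets the acid-sensitive, electron-rich 2-hydroxystilbene.

5 ⇒ 4, and 3 ⇒ 2 ⇒ 1. Protecting-group and one-carbon operations only: acetalisation of 4; methylenation of 2 (cut of the vinyl C=C); O-benzylation of 1. All three end at commercial aldehydes.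

## Other disconnections considered

Alternative 1: The cut is O1–C2 together with C2–C3, a [4+1] assembly of the dihydrofuran ring from a ring-A unit (O1, C7a, C3a, C3 with C9 attached) and the single carbon C2 bearing ring B.
- Forward step: a carbonate base (Cs2CO3, CH2Cl2) would expel sulfinate from the sulfone A2 to give the ortho-quinone methide A4 and would deprotonate the chiral benzylic sulfonium salt A3 (the antipode that furnishes the 2S,3R product). The ylide carbon adds to the exocyclic carbon of A4 (C2–C3), and the ring-A phenoxide then displaces the sulfide at C2 (O1–C2) to give A1. Desilylation and hydrogenolysis would lead to 13.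
- In favour: the route is convergent, and the propanoate chain and C9 are already at their final oxidation levels, so two steps remain after the key step against three in the chosen plan; on this point it is better. The reaction class has precedent for trans-2,3-disubstituted dihydrobenzofurans, whereas the chosen key step has none; here too it is better.
- Against: A4 is an alkyl-substituted quinone methide with hydrogens on the silyloxy-bearing carbon, so tautomerisation to a 2-alkenylphenol or oligomerisation can compete with capture by the ylide. The chiral sulfide is stoichiometric. The very electron-rich A3 can ionise and open a racemic background path. A2 needs its own multi-step ortho-functionalisation of a dihydroferulate, so overall length is at best equal.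
- Comparison: both plans form the ring and both stereocentres in one step. This one relies on face selection in an acyclic ylide addition followed by invertive closure; the chosen plan relies on catalyst-controlled face selection on a rigid (E)-alkene followed by stereospecific insertion, and starts from a stable alkene reached in four steps.

Alternative 2: The cut is C3–C3a; retrosynthetically the dihydrofuran is expanded to a pyran, so the precursor is a 2,3-trans-flavan-3-ol derivative.
- Forward step: buffered aqueous solvolysis of the mesylate A6 would let ring A shift from C4 to C3 through a phenonium ion with inversion at C3, while water opens the bridged ion at the old C4, which becomes C9–OH. This gives A5, and removal of the pivalate would give 13.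
- In favour: the step is stereospecific. C2 is untouched and the trans ring follows from the trans flavan, so no enantioselective catalysis is needed at the key step; on stereochemical certainty, once A6 is in hand, it is the equal or the better of the chosen plan. C9 appears directly as the free alcohol and one step remains afterwards, which is better than the chosen end-game.
- Against: A6 is an unnatural flavan (8-methoxy, 6-alkyl, syringyl-type ring B) that must itself be made as a single enantiomer, for example by asymmetric dihydroxylation of a 1,3-diarylpropene and a trans-selective ring closure. That is a sequence about as long as the whole chosen route. In the solvolysis, migration of ring B from C2, participation of O1, elimination to a flavene and direct substitution at C3 all compete; the pivalate only tempers ring B.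
- Comparison: mechanistically it trades catalyst control for substrate control, at the price of regiochemical competition and a clearly higher step count.

Alternative 3: The cut is O1–C7a, an aryl C–O bond, with C2 and C3 set beforehand in an open chain.
- Forward step: Pd2(dba)3, t-BuBrettPhos and Cs2CO3 in toluene would couple the C2 hydroxyl of A8 with the ring-A triflate to give A7. No bond at C2 is broken, so the configuration set by an auxiliary-controlled syn-aldol reaction is retained and maps onto the trans ring. Fluoride would then remove both silyl groups to give 13.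
- In favour: every reaction type is established, the relative and absolute configuration come from a reliable aldol reaction, ionisation at C2 is avoided altogether, and one step remains after the key step. On predictability and on precedent it is better than the chosen plan.
- Against: the palladium alkoxide of a secondary benzylic alcohol can undergo β-hydride elimination (ketone plus reduced arene). The triflate is flanked by a methoxy group and a branched benzylic carbon, and carbonate can cleave it. A8 needs a long linear sequence (ring-A arylacetic acid with an ortho oxygen, auxiliary on and off, aldol, reduction, selective silylation, triflation) and a stoichiometric auxiliary.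
- Comparison: the stereocentres are made before the ring and with reagent control; the chosen plan makes the ring, both stereocentres and one C–C bond in a single catalytic step and is several steps shorter, but it carries the risk of an untested reaction.

Key step: step 5

Assumption: the sense of induction of the bisoxazoline cannot be derived for this substrate class; the ligand is used as the enantiomer that delivers O1 to the Si face of C2.

## Route

Step 1
Reactants: 1 syringaldehyde (4-hydroxy-3,5-dimethoxybenzaldehyde)
Product: 2 4-(benzyloxy)-3,5-dimethoxybenzaldehyde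
Conditions: BnBr, K2CO3, DMF, 60 °C
Reagents that add atoms: benzyl bromide, BrCc1ccccc1
Why: Williamson etherification of the phenoxide; the benzyl group shields the oxidation-prone ring-B phenol through the palladium and quinone chemistry and later leaves in the hydrogenation that also saturates the side chain.

Step 2
Reactants: 2 4-(benzyloxy)-3,5-dimethoxybenzaldehyde
Product: 3 2-(benzyloxy)-5-ethenyl-1,3-dimethoxybenzene
Conditions: Ph3PCH3Br, KOtBu, THF, 0 °C to rt
Reagents that add atoms: methyltriphenylphosphonium bromide, C[P+](c1ccccc1)(c1ccccc1)c1ccccc1.[Br-]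
Why: Wittig methylenation of a non-enolisable aldehyde with the unstabilised ylide; the electron-rich styrene is kept cold with a radical inhibitor and used promptly.

Step 3
Reactants: 4 5-iodovanillin (4-hydroxy-3-iodo-5-methoxybenzaldehyde)
Product: 5 4-(1,3-dioxolan-2-yl)-2-iodo-6-methoxyphenol
Conditions: ethylene glycol, p-TsOH·H2O (cat.), toluene, reflux, Dean–Stark; Et3N quench
Reagents that add atoms: ethylene glycol, OCCO
Why: Acid-catalysed acetalisation driven by azeotropic removal of water; it is done on the iodoarene so that the later 2-hydroxystilbene never meets acid, and the product is purified on base-washed silica because para-hydroxyaryl acetals hydrolyse easily.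

Step 4
Reactants: 3 2-(benzyloxy)-5-ethenyl-1,3-dimethoxybenzene; 5 4-(1,3-dioxolan-2-yl)-2-iodo-6-methoxyphenol
Product: 6 2-[(E)-2-(4-benzyloxy-3,5-dimethoxyphenyl)ethenyl]-4-(1,3-dioxolan-2-yl)-6-methoxyphenol
Conditions: Pd(OAc)2 (5 mol%), P(o-tol)3 (10 mol%), K2CO3, DMF, 90 °C
Reagents that add atoms: none
Why: Heck reaction: oxidative addition into the C–I bond, syn insertion with aryl transfer to the terminal alkene carbon and syn β-hydride elimination should give the (E)-stilbene; the basic medium leaves the acetal untouched and free ortho-iodophenols are competent partners.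

Step 5
Reactants: 6 2-[(E)-2-(4-benzyloxy-3,5-dimethoxyphenyl)ethenyl]-4-(1,3-dioxolan-2-yl)-6-methoxyphenol
Product: 7 methyl (2S,3S)-2-(4-benzyloxy-3,5-dimethoxyphenyl)-5-(1,3-dioxolan-2-yl)-7-methoxy-2,3-dihydro-1-benzofuran-3-carboxylate (trans)
Conditions: Pd(OCOCF3)2 (10 mol%), Bn-boxax [2,2'-bis(4-benzyl-4,5-dihydrooxazol-2-yl)-1,1'-binaphthyl, axis and centres of like configuration] (20 mol%, the antipode that gives 7), p-benzoquinone (3 equiv), CO (1 atm), MeOH (10 equiv), CH2Cl2, 0 °C to rt
Reagents that add atoms: carbon monoxide, [C-]#[O+]; methanol, CO
Why: Proposed new method: the cationic divalent palladium–bisoxazoline complex should bind the C2=C3 bond of 6 on its Re,Re face, the ring-A phenol oxygen then attacks C2 from the opposite (Si) face in a 5-endo-trig Wacker-type oxypalladation that closes the dihydrofuran ring (O1–C2) and leaves a benzylic C3–palladium bond trans to ring B, CO inserts into that bond with retention, methanolysis of the acylpalladium completes C3–C9 as the methyl ester, and benzoquinone returns zerovalent palladium to the divalent state. The closest known reaction types are the palladium-catalysed intramolecular alkoxycarbonylation of alkenols and 2-allylphenols (enantioselective with bisoxazoline ligands in this same Pd(OCOCF3)2/benzoquinone/CO/methanol system), the 5-endo Wacker cyclisation of 2-hydroxystilbenes to 2-arylbenzofurans and the cyclisation–carbonylation of 2-alkynylphenols; new here is the interception by CO of the benzylic palladium intermediate of a stilbene before β-hydride elimination, and its enantiocontrol. C2 (S) is set by the ligand, which must deliver O1 to the Si face of C2; C3 (S in 7, the trans arrangement) follows from the (E)-geometry of 6 through anti addition and retentive insertion. Because the trans ester is also the more stable epimer at the enolisable C3, any cis ester (for instance from a syn-oxypalladation pathway) should be convertible with a catalytic amine base without touching C2. Regiochemistry is secured by the tether, since attack at C3 would need a four-membered ring, and is helped by the three oxygen substituents of ring B, which stabilise positive charge at C2. The selectivity the step needs most is carbonylation over β-hydride elimination to the 2-arylbenzofuran: the C3–palladium bond is benzylic to ring A and can rest as an η3-benzyl complex on a metal whose other two sites are held by the bidentate ligand, which leaves no free cis site for hydride transfer until CO has bound. A CO atmosphere with only a modest excess of methanol in CH2Cl2 favours insertion and spares the dioxolane from exchange with methanol.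

Step 6
Reactants: 7 methyl (2S,3S)-2-(4-benzyloxy-3,5-dimethoxyphenyl)-5-(1,3-dioxolan-2-yl)-7-methoxy-2,3-dihydro-1-benzofuran-3-carboxylate
Product: 9 (2S,3R)-2-(4-benzyloxy-3,5-dimethoxyphenyl)-3-(hydroxymethyl)-7-methoxy-2,3-dihydro-1-benzofuran-5-carbaldehyde, via dioxolane alcohol 8 (not isolated)
Conditions: LiBH4, THF, 0 °C to rt; then 1 M aq HCl, rt
Reagents that add atoms: water, O
Why: Hydride reduction of the ester by LiBH4 leaves the acetal, the aryl ethers and the benzyl ether alone and does not change C3 spatially (the descriptor becomes R only because CH2OH ranks below C2); aqueous acid then destroys the remaining hydride at once and hydrolyses the electron-rich aryl dioxolane to the aldehyde at room temperature, too mild to ionise C2.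

Step 7
Reactants: 9 (2S,3R)-2-(4-benzyloxy-3,5-dimethoxyphenyl)-3-(hydroxymethyl)-7-methoxy-2,3-dihydro-1-benzofuran-5-carbaldehyde; 10 trimethyl phosphonoacetate
Product: 11 methyl (E)-3-[(2S,3R)-2-(4-benzyloxy-3,5-dimethoxyphenyl)-3-(hydroxymethyl)-7-methoxy-2,3-dihydro-1-benzofuran-5-yl]prop-2-enoate
Conditions: LiCl, DBU, MeCN, rt
Reagents that add atoms: none
Why: Horner–Wadsworth–Emmons olefination in its LiCl/amine variant, which tolerates the free primary alcohol and is too weakly basic to disturb C2 or C3 now that C3 is no longer α to a carbonyl; the alkene geometry is of no consequence because the double bond is hydrogenated next.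

Step 8
Reactants: 11 methyl (E)-3-[(2S,3R)-2-(4-benzyloxy-3,5-dimethoxyphenyl)-3-(hydroxymethyl)-7-methoxy-2,3-dihydro-1-benzofuran-5-yl]prop-2-enoate
Product: 13 methyl 3-[(2S,3R)-2-(4-hydroxy-3,5-dimethoxyphenyl)-3-(hydroxymethyl)-7-methoxy-2,3-dihydro-1-benzofuran-5-yl]propanoate, via saturated benzyl ether 12 (not isolated)
Conditions: H2 (1 atm), 10% Pd/C, EtOAc, rt
Reagents that add atoms: none
Why: Catalytic hydrogenation should saturate the cinnamate double bond first and then hydrogenolyse the primary benzyl aryl ether; the ring C2–O1 bond, a secondary benzylic ether held in a ring, is expected to react more slowly at one atmosphere in a non-acidic solvent, and the reaction is stopped once 12 is consumed.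

## Compound list

1 | syringaldehyde (4-hydroxy-3,5-dimethoxybenzaldehyde) | COc1cc(C=O)cc(OC)c1O | starting material
2 | 4-(benzyloxy)-3,5-dimethoxybenzaldehyde | COc1cc(C=O)cc(OC)c1OCc1ccccc1 | intermediate
3 | 2-(benzyloxy)-5-ethenyl-1,3-dimethoxybenzene | COc1cc(C=C)cc(OC)c1OCc1ccccc1 | intermediate
4 | 5-iodovanillin (4-hydroxy-3-iodo-5-methoxybenzaldehyde) | COc1cc(C=O)cc(I)c1O | starting material
5 | 4-(1,3-dioxolan-2-yl)-2-iodo-6-methoxyphenol | COc1cc(cc(I)c1O)C1OCCO1 | intermediate
6 | 2-[(E)-2-(4-benzyloxy-3,5-dimethoxyphenyl)ethenyl]-4-(1,3-dioxolan-2-yl)-6-methoxyphenol | COc1cc(cc(/C=C/c2cc(OC)c(OCc3ccccc3)c(OC)c2)c1O)C1OCCO1 | intermediate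
7 | methyl (2S,3S)-2-(4-benzyloxy-3,5-dimethoxyphenyl)-5-(1,3-dioxolan-2-yl)-7-methoxy-2,3-dihydro-1-benzofuran-3-carboxylate | O1CCOC1c1cc(OC)c2c(c1)[C@H](C(=O)OC)[C@@H](c1cc(OC)c(OCc3ccccc3)c(OC)c1)O2 | intermediate
8 | [(2S,3R)-2-(4-benzyloxy-3,5-dimethoxyphenyl)-5-(1,3-dioxolan-2-yl)-7-methoxy-2,3-dihydro-1-benzofuran-3-yl]methanol | O1CCOC1c1cc(OC)c2c(c1)[C@H](CO)[C@@H](c1cc(OC)c(OCc3ccccc3)c(OC)c1)O2 | intermediate
9 | (2S,3R)-2-(4-benzyloxy-3,5-dimethoxyphenyl)-3-(hydroxymethyl)-7-methoxy-2,3-dihydro-1-benzofuran-5-carbaldehyde | O=Cc1cc(OC)c2c(c1)[C@H](CO)[C@@H](c1cc(OC)c(OCc3ccccc3)c(OC)c1)O2 | intermediate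
10 | trimethyl phosphonoacetate | COC(=O)CP(=O)(OC)OC | starting material
11 | methyl (E)-3-[(2S,3R)-2-(4-benzyloxy-3,5-dimethoxyphenyl)-3-(hydroxymethyl)-7-methoxy-2,3-dihydro-1-benzofuran-5-yl]prop-2-enoate | COC(=O)/C=C/c1cc(OC)c2c(c1)[C@H](CO)[C@@H](c1cc(OC)c(OCc3ccccc3)c(OC)c1)O2 | intermediate
12 | methyl 3-[(2S,3R)-2-(4-benzyloxy-3,5-dimethoxyphenyl)-3-(hydroxymethyl)-7-methoxy-2,3-dihydro-1-benzofuran-5-yl]propanoate | COC(=O)CCc1cc(OC)c2c(c1)[C@H](CO)[C@@H](c1cc(OC)c(OCc3ccccc3)c(OC)c1)O2 | intermediate
13 | methyl 3-[(2S,3R)-2-(4-hydroxy-3,5-dimethoxyphenyl)-3-(hydroxymethyl)-7-methoxy-2,3-dihydro-1-benzofuran-5-yl]propanoate | COC(=O)CCc1cc(OC)c2c(c1)[C@H](CO)[C@@H](c1cc(OC)c(O)c(OC)c1)O2 | target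

## Step count and least certain steps

Total: 8 steps. Longest linear sequence: 7 steps (1 → 2 → 3 → 6 → 7 → 9 → 11 → 13); step 3 is a one-step branch from 4.

**Key step (step 5).**
- What may go wrong: β-hydride elimination from the C3–palladium intermediate may overtake CO insertion (aromatisation, the normal Wacker outcome). Discrimination between the two faces of a 1,2-diarylalkene in a 5-endo closure may be weak. CO may reduce the catalyst to metal before the quinone reoxidises it. The acetal may exchange with methanol under traces of acid.
- Fallback by known chemistry: the fallback forms C2–C3 by carbenoid C–H insertion in place of the alkene difunctionalisation; it sets out from 2 and 5 and comes back at 7.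
  - Aldehyde 2 is reduced (NaBH4, MeOH) to (4-benzyloxy-3,5-dimethoxyphenyl)methanol F1.
  - F1 is joined to phenol 5 by Mitsunobu etherification (PPh3, DIAD, THF) to give 2-[4-[(4-benzyloxy-3,5-dimethoxyphenyl)methoxy]-3-iodo-5-methoxyphenyl]-1,3-dioxolane F2.
  - Palladium-catalysed coupling of the aryl iodide with the Reformatsky reagent BrZnCH2CO2Me (Pd2(dba)3, XPhos, THF) gives methyl 2-[2-[(4-benzyloxy-3,5-dimethoxyphenyl)methoxy]-5-(1,3-dioxolan-2-yl)-3-methoxyphenyl]acetate F3.
  - Diazo transfer (4-acetamidobenzenesulfonyl azide, DBU, MeCN) gives the corresponding methyl aryldiazoacetate F4.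
  - With Rh2(R-PTTL)4 (dirhodium tetrakis[N-phthaloyl-(R)-tert-leucinate], catalyst enantiomer chosen for 2S) in toluene at low temperature, the carbenoid should insert into the benzylic C–H bond next to the ether oxygen and give the cis-dihydrobenzofuran ester F5.
  - NaOMe in MeOH then epimerises C3 to the trans ester 7.

**Step 3.**
- What may go wrong: acetalisation may stay incomplete because the para-hydroxyl makes the aldehyde a vinylogous acid, and the acetal may revert during isolation.
- Fallback: the order is reversed and the acetal is made without acid or water; it sets out from 4 and 3 and comes back at 6. Heck coupling of 4 with 3 under the conditions of step 4 gives (E)-3-[2-(4-benzyloxy-3,5-dimethoxyphenyl)ethenyl]-4-hydroxy-5-methoxybenzaldehyde F6. F6 is then acetalised aprotically with 1,2-bis(trimethylsilyloxy)ethane and catalytic TMSOTf in CH2Cl2 at −78 °C; a transient phenol silyl ether is lost on work-up.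

**Step 4.**
- What may go wrong: aryl transfer to the internal alkene carbon (the styrene is electron-rich), thermal polymerisation of the styrene, and further palladium-mediated cyclisation of the ortho-hydroxystilbene.
- Fallback: the fallback fixes regiochemistry and geometry in a boron reagent; it sets out from 3 and 5 and comes back at 6. Cross-metathesis of 3 with vinylboronic acid pinacol ester (second-generation Grubbs catalyst, CH2Cl2, reflux) gives 2-[(E)-2-(4-benzyloxy-3,5-dimethoxyphenyl)ethenyl]-4,4,5,5-tetramethyl-1,3,2-dioxaborolane F7. Suzuki–Miyaura coupling of F7 with 5 (PdCl2(dppf), K2CO3, dioxane/water, 80 °C) gives 6.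

**Step 6.**
- What may go wrong: reduction of the newly freed aldehyde if acetal hydrolysis starts before all boron hydride is destroyed, and acid-induced ionisation at C2 with loss of the trans relationship.
- Fallback: hydride and acid never meet, and over-reduction is made harmless; it sets out from 7 and comes back at 9. The acetal is hydrolysed first (PPTS, acetone/water) to methyl (2S,3S)-2-(4-benzyloxy-3,5-dimethoxyphenyl)-5-formyl-7-methoxy-2,3-dihydro-1-benzofuran-3-carboxylate F8. Both carbonyl groups are reduced (LiBH4, THF) to [(2S,3R)-2-(4-benzyloxy-3,5-dimethoxyphenyl)-7-methoxy-2,3-dihydro-1-benzofuran-3,5-diyl]dimethanol F9. Activated MnO2 in CH2Cl2 then oxidises only the benzylic alcohol to give 9.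

**Step 8.**
- What may go wrong: hydrogenolysis of the benzylic C2–O1 bond (ring opening) competing with O-debenzylation, or stalling of the cleavage of the doubly ortho-substituted benzyl ether.
- Fallback: the two tasks are separated and neither uses hydrogen on palladium; it sets out from 11 and comes back at 13. Conjugate reduction with nickel boride (NiCl2·6H2O, NaBH4, MeOH, 0 °C) gives 12. Lewis-acid debenzylation (BCl3, pentamethylbenzene, CH2Cl2, −78 °C) gives 13. This fallback makes no compound outside the list (F0).

## Further compounds

F1 | step 5 | (4-benzyloxy-3,5-dimethoxyphenyl)methanol | COc1cc(CO)cc(OC)c1OCc1ccccc1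
F2 | step 5 | 2-[4-[(4-benzyloxy-3,5-dimethoxyphenyl)methoxy]-3-iodo-5-methoxyphenyl]-1,3-dioxolane | COc1cc(cc(I)c1OCc1cc(OC)c(OCc2ccccc2)c(OC)c1)C1OCCO1
F3 | step 5 | methyl 2-[2-[(4-benzyloxy-3,5-dimethoxyphenyl)methoxy]-5-(1,3-dioxolan-2-yl)-3-methoxyphenyl]acetate | COC(=O)Cc1cc(cc(OC)c1OCc1cc(OC)c(OCc2ccccc2)c(OC)c1)C1OCCO1
F4 | step 5 | methyl 2-diazo-2-[2-[(4-benzyloxy-3,5-dimethoxyphenyl)methoxy]-5-(1,3-dioxolan-2-yl)-3-methoxyphenyl]acetate | COC(=O)C(=[N+]=[N-])c1cc(cc(OC)c1OCc1cc(OC)c(OCc2ccccc2)c(OC)c1)C1OCCO1
F5 | step 5 | methyl (2S,3R)-2-(4-benzyloxy-3,5-dimethoxyphenyl)-5-(1,3-dioxolan-2-yl)-7-methoxy-2,3-dihydro-1-benzofuran-3-carboxylate (cis) | O1CCOC1c1cc(OC)c2c(c1)[C@@H](C(=O)OC)[C@@H](c1cc(OC)c(OCc3ccccc3)c(OC)c1)O2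
F6 | step 3 | (E)-3-[2-(4-benzyloxy-3,5-dimethoxyphenyl)ethenyl]-4-hydroxy-5-methoxybenzaldehyde | COc1cc(C=O)cc(/C=C/c2cc(OC)c(OCc3ccccc3)c(OC)c2)c1O
F7 | step 4 | 2-[(E)-2-(4-benzyloxy-3,5-dimethoxyphenyl)ethenyl]-4,4,5,5-tetramethyl-1,3,2-dioxaborolane | COc1cc(/C=C/B2OC(C)(C)C(C)(C)O2)cc(OC)c1OCc1ccccc1
F8 | step 6 | methyl (2S,3S)-2-(4-benzyloxy-3,5-dimethoxyphenyl)-5-formyl-7-methoxy-2,3-dihydro-1-benzofuran-3-carboxylate | O=Cc1cc(OC)c2c(c1)[C@H](C(=O)OC)[C@@H](c1cc(OC)c(OCc3ccccc3)c(OC)c1)O2
F9 | step 6 | [(2S,3R)-2-(4-benzyloxy-3,5-dimethoxyphenyl)-7-methoxy-2,3-dihydro-1-benzofuran-3,5-diyl]dimethanol | OCc1cc(OC)c2c(c1)[C@H](CO)[C@@H](c1cc(OC)c(OCc3ccccc3)c(OC)c1)O2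
F0 | step 8 | none | none
A1 | alternative 1 | methyl 3-[(2S,3R)-2-(4-benzyloxy-3,5-dimethoxyphenyl)-3-[[tert-butyl(dimethyl)silyl]oxymethyl]-7-methoxy-2,3-dihydro-1-benzofuran-5-yl]propanoate | COC(=O)CCc1cc(OC)c2c(c1)[C@H](CO[Si](C)(C)C(C)(C)C)[C@@H](c1cc(OC)c(OCc3ccccc3)c(OC)c1)O2
A2 | alternative 1 | methyl 3-[3-[2-[tert-butyl(dimethyl)silyl]oxy-1-(4-methylphenyl)sulfonylethyl]-4-hydroxy-5-methoxyphenyl]propanoate (racemic) | COC(=O)CCc1cc(OC)c(O)c(c1)C(CO[Si](C)(C)C(C)(C)C)S(=O)(=O)c1ccc(C)cc1
A3 | alternative 1 | trans-1-[(4-benzyloxy-3,5-dimethoxyphenyl)methyl]-2,5-dimethylthiolan-1-ium tetrafluoroborate (one enantiomer; thiolane stereochemistry not shown) | CC1CCC(C)[S+]1Cc1cc(OC)c(OCc2ccccc2)c(OC)c1.F[B-](F)(F)F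
A4 | alternative 1 | methyl 3-[3-[2-[tert-butyl(dimethyl)silyl]oxyethylidene]-5-methoxy-4-oxocyclohexa-1,5-dien-1-yl]propanoate (ortho-quinone methide) | O=C1C(=CCO[Si](C)(C)C(C)(C)C)C=C(CCC(=O)OC)C=C1OC
A5 | alternative 2 | methyl 3-[(2S,3R)-2-[4-(2,2-dimethylpropanoyloxy)-3,5-dimethoxyphenyl]-3-(hydroxymethyl)-7-methoxy-2,3-dihydro-1-benzofuran-5-yl]propanoate | COC(=O)CCc1cc(OC)c2c(c1)[C@H](CO)[C@@H](c1cc(OC)c(OC(=O)C(C)(C)C)c(OC)c1)O2
A6 | alternative 2 | methyl 3-[(2R,3S)-2-[4-(2,2-dimethylpropanoyloxy)-3,5-dimethoxyphenyl]-8-methoxy-3-(methylsulfonyloxy)-3,4-dihydro-2H-chromen-6-yl]propanoate | COC(=O)CCc1cc(OC)c2c(c1)C[C@H](OS(C)(=O)=O)[C@@H](c1cc(OC)c(OC(=O)C(C)(C)C)c(OC)c1)O2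
A7 | alternative 3 | methyl 3-[(2S,3R)-3-[[tert-butyl(dimethyl)silyl]oxymethyl]-2-[3,5-dimethoxy-4-tri(propan-2-yl)silyloxyphenyl]-7-methoxy-2,3-dihydro-1-benzofuran-5-yl]propanoate | COC(=O)CCc1cc(OC)c2c(c1)[C@H](CO[Si](C)(C)C(C)(C)C)[C@@H](c1cc(OC)c(O[Si](C(C)C)(C(C)C)C(C)C)c(OC)c1)O2
A8 | alternative 3 | methyl 3-[3-[(1S,2R)-3-[tert-butyl(dimethyl)silyl]oxy-1-[3,5-dimethoxy-4-tri(propan-2-yl)silyloxyphenyl]-1-hydroxypropan-2-yl]-5-methoxy-4-(trifluoromethylsulfonyloxy)phenyl]propanoate | COC(=O)CCc1cc(OC)c(OS(=O)(=O)C(F)(F)F)c(c1)[C@H](CO[Si](C)(C)C(C)(C)C)[C@H](O)c1cc(OC)c(O[Si](C(C)C)(C(C)C)C(C)C)c(OC)c1
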